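**Retrosynthetic overview**

- The strategy rests on one feature: the pyranone ring has a single CH, C3, lying between C2 (bonded to O1 and the nonadecyl chain) and the C4 carbonyl. Removing C3 leaves a 2-nonadecylbenzofuran-3-one, so the chromone is built as the one-carbon homologue of that five-membered ring.
- Late disconnections: the two O–methyl bonds and a C3–Br bond lead back to 3-bromo-5,7-dimethoxy-2-nonadecylchromone.
- Key disconnection: the C2–C3 and C3–C4 bonds are cut to dibromocarbene (from bromoform) and a 3-silyloxybenzofuran. The benzene and furan rings are bought; the six-membered ring is formed last, by expansion of the furan.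
- Side chain: the C2–C1' bond goes back to 4,6-dimethoxybenzofuran-3(2H)-one and nonadecanal (aldol condensation, hydrogenation, O-silylation).

Key step: step 5

Remark on the chemistry: the target has no stereocentre. Compound 6 and the transient species 4 and 9 are racemic (4 as a diastereomer mixture; one enantiomer of 9 is drawn), and 5 is expected as the Z isomer; none of this affects the outcome.

**Route**

Step 1
Reactants: 1 1-nonadecanol
Product: 2 nonadecanal
Conditions: TEMPO (cat.), PhI(OAc)2, CH2Cl2, rt
Reagents that add atoms: none
Why: TEMPO-catalysed (oxoammonium) oxidation of a primary alcohol should stop at the aldehyde in the absence of water, and the saturated chain offers no other reactive site.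

Step 2
Reactants: 3 4,6-dimethoxy-1-benzofuran-3(2H)-one; 2 nonadecanal
Product: 5 (2Z)-4,6-dimethoxy-2-nonadecylidene-1-benzofuran-3(2H)-one, via aldol adduct 4 (not isolated)
Conditions: neutral Al2O3, CH2Cl2, rt
Reagents that add atoms: none
Why: Aldol condensation of the aurone type: the C2 methylene, activated by the ketone and the aryloxy oxygen, should enolise on the alumina surface more readily than the aldehyde, and the adduct should dehydrate to the conjugated enone, whose geometry is of no consequence.

Step 3
Reactants: 5 (2Z)-4,6-dimethoxy-2-nonadecylidene-1-benzofuran-3(2H)-one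
Product: 6 4,6-dimethoxy-2-nonadecyl-1-benzofuran-3(2H)-one (racemic)
Conditions: H2 (1 atm), Pd/C, EtOAc, rt
Reagents that add atoms: none
Why: Catalytic hydrogenation should saturate the conjugated exocyclic alkene while the electron-rich aryl ketone and the aryl ethers stay intact; the new C2 stereocentre forms racemic and is erased in step 4.

Step 4
Reactants: 6 4,6-dimethoxy-2-nonadecyl-1-benzofuran-3(2H)-one
Product: 7 tert-butyl[(4,6-dimethoxy-2-nonadecyl-1-benzofuran-3-yl)oxy]dimethylsilane
Conditions: TBSOTf, Et3N, CH2Cl2, 0 °C
Reagents that add atoms: tert-butyldimethylsilyl trifluoromethanesulfonate, CC(C)(C)[Si](C)(C)OS(=O)(=O)C(F)(F)F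
Why: Silyl enol ether formation by soft enolisation: the ketone has only the C2 α-hydrogen, the hard silicon electrophile should go to oxygen, and the product gains the aromaticity of a benzofuran.

Step 5
Reactants: 7 tert-butyl[(4,6-dimethoxy-2-nonadecyl-1-benzofuran-3-yl)oxy]dimethylsilane; 8 bromoform
Product: 11 3-bromo-5,7-dimethoxy-2-nonadecylchromone, via dibromocyclopropane adduct 9 (not isolated), via silyloxybenzopyrylium bromide 10 (not isolated)
Conditions: CHBr3, KOtBu, hexane, −20 °C to rt; then aq. NH4Cl
Reagents that add atoms: bromoform (compound 8), BrC(Br)Br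
Why: Proposed new method: dibromocarbene, formed by alpha-elimination of bromide from the tribromomethyl anion, should add in one cheletropic [2+1] event to the C2=C3 bond of 7, giving the cis-fused cyclopropane 9 whose two stereocentres are fixed by the ring fusion and disappear again. The endo C–Br bond of 9 should then ionise in concert with disrotatory two-electron electrocyclic cleavage of the old C2–C3 bond, so that the six-membered ring arises by ring expansion of the furan (not by a cyclisation) and the carbene carbon becomes C3, bonded to C2 and C4. The cation formed, 3-bromo-4-silyloxybenzopyrylium 10, is aromatic and carries two oxygen donors, and loss of the silyl group to bromide or on aqueous work-up should leave the C4 carbonyl. The closest known reactions are the dihalocarbene cyclopropanation and ring enlargement of cyclic silyl enol ethers to 2-halocycloalkenones and the Ciamician–Dennstedt-type enlargement of indoles and benzofurans; the combination on a 3-silyloxybenzofuran has not been shown. The step needs the carbene to choose the enol ether over the dimethoxybenzene ring, which the two oxygen donors on a weakly aromatic C=C bond should secure, and it needs the silyl enol ether to outlive the base, which the bulky tert-butyldimethylsilyl group and solid KOtBu in hexane at low temperature should secure. No regiochemical question arises, since a geminal dibromide always has one bromine endo and both C–C bonds to the new carbon are made in the addition.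

Step 6
Reactants: 11 3-bromo-5,7-dimethoxy-2-nonadecylchromone
Product: 12 5,7-dimethoxy-2-nonadecylchromone
Conditions: Pd(PPh3)4 (cat.), HCO2Na, DMF, 90 °C
Reagents that add atoms: none
Why: Palladium-catalysed formate hydrogenolysis: zerovalent palladium should insert into the C3–Br bond of the α-bromo enone, formate should deliver hydride with loss of CO2, and reductive elimination should give the C3–H bond without touching the methyl ethers or the chain.

Step 7
Reactants: 12 5,7-dimethoxy-2-nonadecylchromone
Product: 14 5,7-dihydroxy-2-nonadecylchromone, via bis(dibromoboryl) ether 13 (not isolated)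
Conditions: BBr3 (excess), CH2Cl2, −78 °C to rt; then H2O
Reagents that add atoms: none
Why: BBr3 ether cleavage: boron should coordinate each methoxy oxygen (the C5 ether helped by chelation to the C4 carbonyl), bromide should remove the methyl group by SN2, and hydrolysis of the aryl borates should free both phenols while the chromone and the saturated chain survive.

**Compound list**

1 | 1-nonadecanol | CCCCCCCCCCCCCCCCCCCO | starting material
2 | nonadecanal | CCCCCCCCCCCCCCCCCCC=O | intermediate
3 | 4,6-dimethoxy-1-benzofuran-3(2H)-one | COc1cc(OC)c2c(c1)OCC2=O | starting material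
4 | 2-(1-hydroxynonadecyl)-4,6-dimethoxy-1-benzofuran-3(2H)-one (aldol adduct, diastereomer mixture, racemic) | CCCCCCCCCCCCCCCCCCC(O)C1Oc2cc(OC)cc(OC)c2C1=O | intermediate (not isolated)
5 | (2Z)-4,6-dimethoxy-2-nonadecylidene-1-benzofuran-3(2H)-one | CCCCCCCCCCCCCCCCCC/C=C1\Oc2cc(OC)cc(OC)c2C1=O | intermediate
6 | 4,6-dimethoxy-2-nonadecyl-1-benzofuran-3(2H)-one (racemic) | CCCCCCCCCCCCCCCCCCCC1Oc2cc(OC)cc(OC)c2C1=O | intermediate
7 | tert-butyl[(4,6-dimethoxy-2-nonadecyl-1-benzofuran-3-yl)oxy]dimethylsilane | CCCCCCCCCCCCCCCCCCCc1oc2cc(OC)cc(OC)c2c1O[Si](C)(C)C(C)(C)C | intermediate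
8 | bromoform | BrC(Br)Br | starting material
9 | cis-fused 1,1-dibromo-6b-[(tert-butyldimethylsilyl)oxy]-4,6-dimethoxy-1a-nonadecyl-1a,6b-dihydro-1H-cyclopropa[b][1]benzofuran (racemic, one enantiomer drawn) | CCCCCCCCCCCCCCCCCCC[C@]12Oc3cc(OC)cc(OC)c3[C@@]1(O[Si](C)(C)C(C)(C)C)C2(Br)Br | intermediate (not isolated)
10 | 3-bromo-4-[(tert-butyldimethylsilyl)oxy]-5,7-dimethoxy-2-nonadecylchromenylium bromide | CCCCCCCCCCCCCCCCCCCc1[o+]c2cc(OC)cc(OC)c2c(O[Si](C)(C)C(C)(C)C)c1Br.[Br-] | intermediate (not isolated)
11 | 3-bromo-5,7-dimethoxy-2-nonadecylchromone | CCCCCCCCCCCCCCCCCCCc1oc2cc(OC)cc(OC)c2c(=O)c1Br | intermediate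
12 | 5,7-dimethoxy-2-nonadecylchromone | CCCCCCCCCCCCCCCCCCCc1cc(=O)c2c(OC)cc(OC)cc2o1 | intermediate
13 | 5,7-bis[(dibromoboranyl)oxy]-2-nonadecylchromone | CCCCCCCCCCCCCCCCCCCc1cc(=O)c2c(OB(Br)Br)cc(OB(Br)Br)cc2o1 | intermediate (not isolated)
14 | 5,7-dihydroxy-2-nonadecylchromone | CCCCCCCCCCCCCCCCCCCc1cc(=O)c2c(O)cc(O)cc2o1 | target

**Step count**

Total steps: 7. Longest linear sequence: 7 steps (1-nonadecanol 1 to target 14); 6 steps from benzofuranone 3.

**Steps most likely to fail**

Step 5 (proposed new method). The Si–O bond may be cleaved by tert-butoxide before the carbene adds. The carbene may also add only slowly to the crowded tetrasubstituted C2=C3 bond next to the C4 methoxy group, or excess base may attack the bromochromone once formed. The fallback uses known chemistry and sets out from silyl enol ether 7. Ozonolysis (O3, CH2Cl2, −78 °C; then Me2S) should cleave the enol ether double bond to tert-butyldimethylsilyl 2-(icosanoyloxy)-4,6-dimethoxybenzoate F1. In F1 the old C2 is the carbonyl of an aryl icosanoate and the old C3 is a silyl ester. Treatment of F1 with (trimethylsilyl)methylenetriphenylphosphorane in THF at reflux should acylate the ylide at the silyl ester to give the acylphosphorane 3,5-dimethoxy-2-[(triphenylphosphoranylidene)acetyl]phenyl icosanoate F2. F2 should close by intramolecular Wittig olefination of the neighbouring ester carbonyl, a known chromone synthesis, so that C3 comes from the ylide carbon. The fallback comes back to the route at compound 12 and therefore replaces steps 5 and 6.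

Step 2. The enolisable long-chain aldehyde may self-condense on the basic surface faster than the benzofuranone captures it, or a second benzofuranone may add in Michael fashion to the alkylidene product. The fallback sets out from benzofuranone 3 and aldehyde 2 and avoids basic enolate chemistry. Compound 3 is silylated (TBSOTf, Et3N, CH2Cl2, 0 °C) to tert-butyl[(4,6-dimethoxy-1-benzofuran-3-yl)oxy]dimethylsilane F3. A Mukaiyama aldol addition of F3 to 2 (TiCl4, CH2Cl2, −78 °C) should give the β-hydroxy ketone 4, now isolated. Mesylation (MsCl, Et3N, CH2Cl2, 0 °C) should give 1-(4,6-dimethoxy-3-oxo-2,3-dihydro-1-benzofuran-2-yl)nonadecyl methanesulfonate F4, and E1cB elimination with DBU should give the alkylidene compound. The fallback comes back to the route at compound 5.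

Step 6. Palladium hydride may also reduce the C2=C3 bond, giving over-reduction to the chromanone, or oxidative addition into the hindered, electron-rich C3–Br bond may stall. The fallback sets out from bromochromone 11 and replaces the organopalladium pathway by a radical chain reduction with (Me3Si)3SiH and AIBN in toluene at 80 °C. Bromine abstraction by the silyl radical and hydrogen transfer to the C3 vinyl radical involve neither a metal hydride nor an oxidative addition. The fallback makes no new compound (F0) and comes back to the route at compound 12.

**Further compounds**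

F1 | step 5 | tert-butyldimethylsilyl 2-(icosanoyloxy)-4,6-dimethoxybenzoate | CCCCCCCCCCCCCCCCCCCC(=O)Oc1cc(OC)cc(OC)c1C(=O)O[Si](C)(C)C(C)(C)C
F2 | step 5 | 3,5-dimethoxy-2-[(triphenylphosphoranylidene)acetyl]phenyl icosanoate | CCCCCCCCCCCCCCCCCCCC(=O)Oc1cc(OC)cc(OC)c1C(=O)C=P(c1ccccc1)(c1ccccc1)c1ccccc1
F3 | step 2 | tert-butyl[(4,6-dimethoxy-1-benzofuran-3-yl)oxy]dimethylsilane | COc1cc(OC)c2c(O[Si](C)(C)C(C)(C)C)coc2c1
F4 | step 2 | 1-(4,6-dimethoxy-3-oxo-2,3-dihydro-1-benzofuran-2-yl)nonadecyl methanesulfonate | CCCCCCCCCCCCCCCCCCC(OS(C)(=O)=O)C1Oc2cc(OC)cc(OC)c2C1=O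
F0 | step 6 | none | none
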